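**Plan**
- Cuts, in order: the O7–S bond (sulfate carried as its neutral 2,2,2-trichloroethyl diester) together with four O-benzyl masks. Then C2 (ring C)–C1' (ring B). Last O1–C2 and C2–C3 of ring C, back to an acetophenone that already holds all ring-A oxygens plus a one-carbon unit.
- Forward order: ring A is bought. Ring C is closed first as a chromone with a bare C2–H. O7 is singled out on this small fragment, where no 4'-OH competes. Ring B is joined last as an intact aryl bromide.
- Enabling feature: C2–H of the γ-pyrone ring lies next to O1 and is vinylogously tied to C4=O, and the peri pair C4=O/O5 binds MgCl2. A zinc amide can therefore deprotonate C2. This reverses the polarity of a natively electrophilic carbon, so it can be united with the equally electrophilic C1'–Br carbon.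
- End game: MOM off O7, sulfation of the only free OH, one reductive operation that removes the trichloroethyl group and all benzyl groups, then H+ exchange.
- Stereochemistry: the target is flat and achiral (no stereocentre, no configured double bond), so nothing has to be set or preserved.

Key step: step 6

Assumption: the target has no stereocentre, so the demand for a single enantiomer is met trivially; the sulfate is delivered as the free hydrogen sulfate drawn, released from its more stable ammonium salt only in the last operation.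

Step 1
Reactants: 1 2'-hydroxy-4',5',6'-trimethoxyacetophenone
Product: 3 5,6,7-trimethoxy-4H-chromen-4-one, via enaminone 2 (not isolated)
Conditions: DMF-DMA, toluene, 95 °C; evaporate; conc. HCl, CH2Cl2, 40 °C
Reagents that add atoms: N,N-dimethylformamide dimethyl acetal (DMF-DMA), COC(OC)N(C)C
Why: Enaminone route to chromones: the formamide acetal condenses with the acetyl CH3 to give 2, and in acid the phenol OH adds to the β-carbon and dimethylamine is expelled (6-endo-trig addition–elimination), which closes ring C and leaves C2 and C3 as plain CH.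

Step 2
Reactants: 3 5,6,7-trimethoxy-4H-chromen-4-one
Product: 4 5,6,7-trihydroxy-4H-chromen-4-one
Conditions: BBr3 (excess), CH2Cl2, −78 °C to rt; ice-water
Reagents that add atoms: none
Why: Exhaustive BBr3 cleavage of aryl methyl ethers (Lewis-acid dealkylation) frees all three phenols so that they can be re-masked with groups that later leave without acid, and the pyrone ring offers BBr3 nothing else to attack.

Step 3
Reactants: 4 5,6,7-trihydroxy-4H-chromen-4-one
Product: 5 5,6-dihydroxy-7-(methoxymethoxy)-4H-chromen-4-one
Conditions: MOMCl (1.05 equiv), K2CO3 (1.1 equiv), acetone, 0 °C to rt, Ar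
Reagents that add atoms: chloromethyl methyl ether (MOMCl), COCCl
Why: Williamson-type O-alkylation under acidity control: 7-OH is para to C4a and so a vinylogous carboxylic acid, 5-OH is locked in the hydrogen bond to C4=O and 6-OH is flanked on both sides, the same preference that allows mono-alkylation of 5,6,7-trihydroxyflavones at O7.

Step 4
Reactants: 5 5,6-dihydroxy-7-(methoxymethoxy)-4H-chromen-4-one
Product: 6 5,6-bis(benzyloxy)-7-(methoxymethoxy)-4H-chromen-4-one
Conditions: BnBr (3 equiv), K2CO3, DMF, 60 °C, Ar
Reagents that add atoms: benzyl bromide, BrCc1ccccc1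
Why: Williamson ether synthesis with excess benzyl bromide in warm DMF alkylates O6 and then the hydrogen-bonded O5, while the MOM acetal and the 2,3-unsubstituted pyrone tolerate the non-nucleophilic carbonate base.

Step 5
Reactants: 7 4-bromocatechol
Product: 8 4-bromo-1,2-bis(benzyloxy)benzene
Conditions: BnBr (2.3 equiv), K2CO3, acetone, reflux
Reagents that add atoms: benzyl bromide, BrCc1ccccc1
Why: Double Williamson ether synthesis on both catechol OH groups, under which the aryl bromide is inert.

Step 6
Reactants: 6 5,6-bis(benzyloxy)-7-(methoxymethoxy)-4H-chromen-4-one; 8 4-bromo-1,2-bis(benzyloxy)benzene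
Product: 10 5,6-bis(benzyloxy)-2-[3,4-bis(benzyloxy)phenyl]-7-(methoxymethoxy)-4H-chromen-4-one, via C2-zincated chromone 9 (not isolated)
Conditions: TMP2Zn·2MgCl2·2LiCl (commercial solution, 0.6 equiv), THF, −30 to 0 °C; then 8, Pd(OAc)2 (2 mol %), SPhos (4 mol %), 50 °C
Reagents that add atoms: none
Why: The MgCl2 of the base binds the peri pocket formed by C4=O and the 5-benzyloxy oxygen, which pushes ring C towards a 4-oxidopyrylium form and makes C2–H, the sp2 C–H next to O1, the most acidic position; the hindered zinc amide removes it and turns the natively electrophilic β-carbon C2 into a carbon nucleophile (polarity reversal) whose covalent C–Zn bond does not add to C4=O or to a second chromone. Oxidative addition of Pd(0)/SPhos into the C–Br bond of 8, transmetalation from 9 and reductive elimination then join C2 to C1' (Lewis-acid-assisted C–H zincation followed by Negishi cross-coupling, a reaction type already shown to turn 2-unsubstituted chromones into flavones). No ring is closed and no stereocentre is formed. The step needs site selectivity for C2 over C3 (which is favoured only when the base itself coordinates to a free C4=O), over C8–H between O1 and the OMOM group, and over the benzylic OCH2 groups; the Lewis acid on the carbonyl secures the first, and the low basicity of the zinc amide, which does not metalate plain alkoxyarenes or ethers, secures the others. Both chromonyl groups on zinc are transferred, and 8 brings ring B with its oxygens masked by the same benzyl groups as O5 and O6, so the full carbon skeleton and the final protecting-group pattern arise in one operation from a chromone that carries no halogen or other activating group at C2.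

Step 7
Reactants: 10 5,6-bis(benzyloxy)-2-[3,4-bis(benzyloxy)phenyl]-7-(methoxymethoxy)-4H-chromen-4-one
Product: 11 5,6-bis(benzyloxy)-2-[3,4-bis(benzyloxy)phenyl]-7-hydroxy-4H-chromen-4-one
Conditions: conc. HCl (cat.), MeOH–THF 1:1, 45 °C
Reagents that add atoms: none
Why: Acid-catalysed acetal exchange (MOM cleavage) frees only O7, because benzyl aryl ethers and the flavone core are stable to dilute HCl at this temperature, and even partial loss of the peri 5-O-benzyl group would be harmless since a chelated 5-OH is not sulfated in step 8.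

Step 8
Reactants: 11 5,6-bis(benzyloxy)-2-[3,4-bis(benzyloxy)phenyl]-7-hydroxy-4H-chromen-4-one
Product: 12 5,6-bis(benzyloxy)-2-[3,4-bis(benzyloxy)phenyl]-4-oxo-4H-chromen-7-yl 2,2,2-trichloroethyl sulfate
Conditions: Cl3CCH2OSO2Cl (1.5 equiv), Et3N, DMAP (cat.), THF, 0 °C to rt
Reagents that add atoms: 2,2,2-trichloroethyl chlorosulfate, ClS(=O)(=O)OCC(Cl)(Cl)Cl
Why: O-sulfonylation of the single free phenol with a chlorosulfate ester (protected-sulfate method) fixes the sulfate at O7 as a neutral diester that can be chromatographed, DMAP acting as sulfuryl-transfer catalyst.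

Step 9
Reactants: 12 5,6-bis(benzyloxy)-2-[3,4-bis(benzyloxy)phenyl]-4-oxo-4H-chromen-7-yl 2,2,2-trichloroethyl sulfate
Product: 14 6-hydroxyluteolin 7-sulfate [2-(3,4-dihydroxyphenyl)-5,6-dihydroxy-4-oxo-4H-chromen-7-yl hydrogen sulfate], via ammonium salt 13 (not isolated)
Conditions: 10% Pd/C, HCO2NH4 (excess), MeOH–THF, rt, Ar; filter; Dowex 50WX8 (H+ form), H2O, 4 °C; C18 plug; freeze-dry
Reagents that add atoms: none
Why: Pd-catalysed transfer hydrogenolysis cleaves the four benzyl aryl ethers and the same Pd/formate system removes the trichloroethyl group by reductive β-elimination (both known deprotections, run at near-neutral pH where the aryl sulfate anion is safe), and cold passage over a sulfonic-acid resin exchanges NH4+ for H+ to give the hydrogen sulfate as drawn.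

**Compound list**
1 | 2'-hydroxy-4',5',6'-trimethoxyacetophenone | CC(=O)c1c(O)cc(OC)c(OC)c1OC | starting material
2 | (E)-3-(dimethylamino)-1-(6-hydroxy-2,3,4-trimethoxyphenyl)prop-2-en-1-one | CN(C)/C=C/C(=O)c1c(O)cc(OC)c(OC)c1OC | intermediate
3 | 5,6,7-trimethoxy-4H-chromen-4-one | O=c1ccoc2cc(OC)c(OC)c(OC)c12 | intermediate
4 | 5,6,7-trihydroxy-4H-chromen-4-one | O=c1ccoc2cc(O)c(O)c(O)c12 | intermediate
5 | 5,6-dihydroxy-7-(methoxymethoxy)-4H-chromen-4-one | O=c1ccoc2cc(OCOC)c(O)c(O)c12 | intermediate
6 | 5,6-bis(benzyloxy)-7-(methoxymethoxy)-4H-chromen-4-one | O=c1ccoc2cc(OCOC)c(OCc3ccccc3)c(OCc3ccccc3)c12 | intermediate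
7 | 4-bromocatechol | Oc1ccc(Br)cc1O | starting material
8 | 4-bromo-1,2-bis(benzyloxy)benzene | Brc1ccc(OCc2ccccc2)c(OCc2ccccc2)c1 | intermediate
9 | bis[5,6-bis(benzyloxy)-7-(methoxymethoxy)-4-oxo-4H-chromen-2-yl]zinc (MgCl2/LiCl complex) | O=c1cc([Zn]c2cc(=O)c3c(OCc4ccccc4)c(OCc4ccccc4)c(OCOC)cc3o2)oc2cc(OCOC)c(OCc3ccccc3)c(OCc3ccccc3)c12 | intermediate
10 | 5,6-bis(benzyloxy)-2-[3,4-bis(benzyloxy)phenyl]-7-(methoxymethoxy)-4H-chromen-4-one | O=c1cc(-c2ccc(OCc3ccccc3)c(OCc3ccccc3)c2)oc2cc(OCOC)c(OCc3ccccc3)c(OCc3ccccc3)c12 | intermediate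
11 | 5,6-bis(benzyloxy)-2-[3,4-bis(benzyloxy)phenyl]-7-hydroxy-4H-chromen-4-one | O=c1cc(-c2ccc(OCc3ccccc3)c(OCc3ccccc3)c2)oc2cc(O)c(OCc3ccccc3)c(OCc3ccccc3)c12 | intermediate
12 | 5,6-bis(benzyloxy)-2-[3,4-bis(benzyloxy)phenyl]-4-oxo-4H-chromen-7-yl 2,2,2-trichloroethyl sulfate | O=c1cc(-c2ccc(OCc3ccccc3)c(OCc3ccccc3)c2)oc2cc(OS(=O)(=O)OCC(Cl)(Cl)Cl)c(OCc3ccccc3)c(OCc3ccccc3)c12 | intermediate
13 | ammonium 2-(3,4-dihydroxyphenyl)-5,6-dihydroxy-4-oxo-4H-chromen-7-yl sulfate | [NH4+].O=c1cc(-c2ccc(O)c(O)c2)oc2cc(OS(=O)(=O)[O-])c(O)c(O)c12 | intermediate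
14 | 6-hydroxyluteolin 7-sulfate | O=c1cc(-c2ccc(O)c(O)c2)oc2cc(OS(=O)(=O)O)c(O)c(O)c12 | target

Total step count: 9. Longest linear sequence: 8 (steps 1–4 and 6–9).

**Steps most likely to fail**

Step 6. Deprotonation may stray to C3 or C8. Zincation of the donor-rich chromone may be sluggish. The organozinc may also decay by ring opening before it couples. The fallback sets out from 6 and 8 and comes back at 10, and it forms the same bond in the natural polarity sense.
- Bromide 8 is converted by Br/Li exchange (n-BuLi, THF, −78 °C), B(OiPr)3 and aqueous acid into 3,4-bis(benzyloxy)phenylboronic acid F1.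
- Pd(II)-catalysed conjugate addition of F1 to C2 of 6 (Pd(TFA)2, 2,2'-bipyridine, NH4PF6, H2O, 1,2-dichloroethane, 60 °C) should give racemic 5,6-bis(benzyloxy)-2-[3,4-bis(benzyloxy)phenyl]-7-(methoxymethoxy)chroman-4-one F2.
- Dehydrogenation of C2–C3 with DDQ in hot dioxane erases the transient stereocentre and gives 10.

Step 3. Discrimination between O7 and O6 may be insufficient. Over-alkylation and air oxidation of the pyrogallol-type anion may also erode the mono-ether. The fallback sets out from 4 and comes back at 11, and it avoids free phenoxide altogether.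
- A Mitsunobu etherification (4-methoxybenzyl alcohol, PPh3, DIAD, THF, 0 °C) engages first the phenol acidic enough to protonate the betaine. It should give 5,6-dihydroxy-7-[(4-methoxybenzyl)oxy]-4H-chromen-4-one F3.
- Benzylation as in step 4 gives 5,6-bis(benzyloxy)-7-[(4-methoxybenzyl)oxy]-4H-chromen-4-one F4.
- Zincation and Negishi coupling with 8 as in step 6 gives 5,6-bis(benzyloxy)-2-[3,4-bis(benzyloxy)phenyl]-7-[(4-methoxybenzyl)oxy]-4H-chromen-4-one F5.
- TFA/anisole in CH2Cl2 at 0 °C removes the 4-methoxybenzyl group alone to give 11.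

Step 9. Transfer hydrogenation may saturate C2=C3. The crowded 5- and 6-benzyl groups may leave only slowly. The O–S bond may hydrolyse while the compound is in its acid form. The fallback sets out from 12 and comes back at 13, and it uses no palladium and no hydrogen source on the flavone.
- BCl3 with pentamethylbenzene as cation scavenger (CH2Cl2, −78 °C) removes the four benzyl groups while the sulfate is still the acid-stable neutral diester. This gives 2-(3,4-dihydroxyphenyl)-5,6-dihydroxy-4-oxo-4H-chromen-7-yl 2,2,2-trichloroethyl sulfate F6.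
- Zinc dust and ammonium formate in MeOH at rt then fragment the trichloroethyl ester to give 13.
- The salt 13 is exchanged on the resin as in step 9, or kept as the storage form.

**Further compounds**
F1 | step 6 | 3,4-bis(benzyloxy)phenylboronic acid | OB(O)c1ccc(OCc2ccccc2)c(OCc2ccccc2)c1
F2 | step 6 | racemic 5,6-bis(benzyloxy)-2-[3,4-bis(benzyloxy)phenyl]-7-(methoxymethoxy)chroman-4-one | O=C1CC(c2ccc(OCc3ccccc3)c(OCc3ccccc3)c2)Oc2cc(OCOC)c(OCc3ccccc3)c(OCc3ccccc3)c21
F3 | step 3 | 5,6-dihydroxy-7-[(4-methoxybenzyl)oxy]-4H-chromen-4-one | O=c1ccoc2cc(OCc3ccc(OC)cc3)c(O)c(O)c12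
F4 | step 3 | 5,6-bis(benzyloxy)-7-[(4-methoxybenzyl)oxy]-4H-chromen-4-one | O=c1ccoc2cc(OCc3ccc(OC)cc3)c(OCc3ccccc3)c(OCc3ccccc3)c12
F5 | step 3 | 5,6-bis(benzyloxy)-2-[3,4-bis(benzyloxy)phenyl]-7-[(4-methoxybenzyl)oxy]-4H-chromen-4-one | O=c1cc(-c2ccc(OCc3ccccc3)c(OCc3ccccc3)c2)oc2cc(OCc3ccc(OC)cc3)c(OCc3ccccc3)c(OCc3ccccc3)c12
F6 | step 9 | 2-(3,4-dihydroxyphenyl)-5,6-dihydroxy-4-oxo-4H-chromen-7-yl 2,2,2-trichloroethyl sulfate | O=c1cc(-c2ccc(O)c(O)c2)oc2cc(OS(=O)(=O)OCC(Cl)(Cl)Cl)c(O)c(O)c12
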